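Noon and winter are one charge read at two times, so the question is how far the free monomer has gone into chains by each time.

| setting | violet | noon | winter |
|---|---|---|---|
| free monomer | 0.10 M | 0.10 M | 0.10 M |
| initiator | 15 mM | 7.5 mM | 7.5 mM |
| remark | run made earlier |  |  |
| time |  | 15 min | 5.0 min |

- violet (time / s: monomer in chains / %): 10.0: 10.0; 15.0: 12.3; 25.0: 17.9; 50.0: 25.7; 90.0: 32.5

(readings scatter by 0.3 percentage points)

- the average divides the monomer in chains by the number of chains begun, living and dead together
- the earlier runs do not show the number of chains; that part of a forecast is a guess
- no earlier run changes the charge of initiator; that part of a forecast is a guess

1. which of the two ends with the longer chains by the average number of monomer units in a chain (chains begun, living or dead) ("neither" if they lie within 10 %) (noon / winter / neither)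
2. average number of monomer units in a chain (chains begun, living or dead) at the end, noon
3. average number of monomer units in a chain (chains begun, living or dead) at the end, winter

We carry one quantity, the ceiling length 13.3: [free monomer] charged divided by [initiator] charged, the average length if the whole charge of free monomer stood in chains and each initiator began one chain, which is our guess. The average length, the field's number-average degree of polymerisation, is then the ceiling times the fraction of the charge in chains.

The violet run rose 7.9 percentage points in 15.0 s early but 6.8 points in 40.0 s late, so per second it slowed. We guess that a flask with less initiator climbs no faster than that late rate from the last violet reading on. Held for winter's time, this gives a roof of 9.09. Held for noon's time, it runs past the whole charge, so noon's roof stays the ceiling.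

From below, winter's charge of initiator times its time exceeds that of the last violet reading, and noon's exceeds it further. If that product orders conversion, which is another guess, both flasks reach at least 32.5 %, a floor of 4.33.

The forecast gives 6.6 for noon and 5.1 for winter, inside both brackets, and picks noon: “Noon wins regardless, since chain counts are equal”.

The flasks give 5.83 for noon, inside its bracket, and 4.31 for winter, which lies 0.0251 under the floor, itself taken from a scattered reading, and noon ends longer.

    free monomer + initiator → living end + monomer in chains (k = 0.830 L mol⁻¹ s⁻¹)
    free monomer + living end → monomer in chains + living end, rate k2*[living end]*[free monomer] (k = 0.410 L mol⁻¹ s⁻¹)
    monomer in chains + living end → free monomer + living end, rate k3*[living end] as long as [monomer in chains] is above zero (k = 0.00800 s⁻¹)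
    2 living end → dead end (k = 0.730 L mol⁻¹ s⁻¹)

Noon and winter share the ceiling, so their gap lies in the monomer in chains, and the difference in time is the main reason for it: winter left for noon's time gives 5.83 instead of 4.31. With 0 % of the initiator left in noon and 0 % in winter, the ceiling times 43.7 % gives 5.83 for noon, and times 32.3 % gives 4.31 for winter. In a neighbour of noon, charged with 0.030 M of initiator and with 0 % of it left at the end, the ceiling drops to 3.33, and times 64.9 % it gives 2.16, where that flask stands at 2.16.

The readings come from a simulation with made-up constants; the scatter is artificial.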